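**Retrosynthetic overview**
1. The last C–C bond is C4–C1'. After phenol deprotection, the target goes back to a C4 benzylic cation of ring C, stabilised by O1 (ortho) and 7-OMe (para) on ring A, and an (E)-4-hydroxystyryl trifluoroborate.
2. The cation comes from a flavan-4-ol. This alcohol is obtained as one enantiomer from a racemic 2,3-trans-3-benzylflavanone by dynamic kinetic resolution, because C2 (retro-oxa-Michael) and C3 (enolisation) are both labile next to a C4 ketone.
3. Ring C is the only ring that has to be formed, since all arene rings are bought. It closes in one operation from an acyclic enol silane and 2,4-dimethoxybenzaldehyde: C3 adds to the formyl carbon (C2–C3), and the aldehyde oxygen then displaces fluoride from C8a (O1–C8a).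
4. The enabling feature is that C4 sits between C3 and C4a of ring A. At the ketone level it makes C3 an enolate carbon and turns C8a–F into a vinylogous acyl fluoride, a 1,4 donor/acceptor pair that matches the C=O dipole. The expelled fluoride removes the silyl group of the next molecule.
5. The enol silane comes from two commercial arenes by Claisen–Schmidt condensation and 1,4-hydrosilylation.

Key step: step 3

Remark: chroman numbering is used (O1, C2, C3, C4, C4a, C5–C8, C8a; C1'/C2' are the styryl carbons; ring A is the benzo ring, ring B the 2,4-dimethoxyphenyl group, ring C the pyran). The given SMILES is read as the (2R,3R,4R), 2,3-trans-3,4-trans (all-equatorial) isomer. Racemic compounds are drawn as the enantiomer that is carried on.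

**Step 1**
Reactants: 1 1-(2-fluoro-4-methoxyphenyl)ethan-1-one; 2 4-(allyloxy)benzaldehyde
Product: 3 (E)-3-[4-(allyloxy)phenyl]-1-(2-fluoro-4-methoxyphenyl)prop-2-en-1-one
Conditions: NaOH (aq, 0.5 equiv), EtOH, 0 °C to rt
Reagents that add atoms: none
Why: Claisen–Schmidt condensation, in which the methyl ketone enolate adds to the non-enolisable aldehyde and E1cB dehydration should give the conjugated E-enone, the aryl fluoride being too weakly activated to react with hydroxide at room temperature.

**Step 2**
Reactants: 3 (E)-3-[4-(allyloxy)phenyl]-1-(2-fluoro-4-methoxyphenyl)prop-2-en-1-one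
Product: 4 (Z)-{[3-[4-(allyloxy)phenyl]-1-(2-fluoro-4-methoxyphenyl)prop-1-en-1-yl]oxy}dimethyl(phenyl)silane
Conditions: [(PPh3)CuH]6 (2 mol %), PhMe2SiH (1.3 equiv), toluene, rt
Reagents that add atoms: dimethylphenylsilane, C[SiH](C)c1ccccc1
Why: Copper hydride-catalysed 1,4-hydrosilylation, in which hydride goes to the beta carbon of the s-cis enone and the copper enolate is silylated by the silane, which should give the enol silane regiospecifically at C3 (Z expected, geometry not carried into the product) and leave the allyl alkene and the C–F bond untouched.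

**Step 3**
Reactants: 4 (Z)-{[3-[4-(allyloxy)phenyl]-1-(2-fluoro-4-methoxyphenyl)prop-1-en-1-yl]oxy}dimethyl(phenyl)silane; 5 2,4-dimethoxybenzaldehyde
Product: 8 (±)-trans-3-[4-(allyloxy)benzyl]-2-(2,4-dimethoxyphenyl)-7-methoxychroman-4-one (2R*,3S*), via ammonium enolate 6 (not isolated), via ammonium aldolate 7 (not isolated)
Conditions: 5 (1.05 equiv), anhydrous Me4NF (10 mol %), 4 Å molecular sieves, DMF, −20 °C to 40 °C
Reagents that add atoms: none
Why: Proposed new method: catalytic fluoride strips the silyl group from 4 to give the naked enolate 6, whose C3 adds to the formyl carbon of 5 (C2–C3 bond), and the alkoxide oxygen of 7 then attacks C8a of ring A, which the ortho C4 ketone has turned into a vinylogous acyl fluoride, so that addition–elimination closes ring C (O1–C8a bond) and releases the fluoride that desilylates the next molecule of 4, the strong Si–F bond of PhMe2SiF driving a chain that needs no stoichiometric base. The closest known reaction types are the fluoride-catalysed aldol addition of enol silanes, the fluoride-catalysed SNAr etherification of silyl ethers with activated aryl fluorides, and the tandem imine-addition/SNAr annulation of 2-fluoroaryl ketones to dihydroquinolinones. Ring C closes as a six-membered ring by formal 6-endo-trig attack of oxygen on the C8a=C4a–C4=O unit followed by loss of fluoride. The aldol addition is reversible, so the diastereomeric aldolates should drain through the chair-like closure that holds the C2 aryl and C3 benzyl groups equatorial, and C3 of 8 (alpha to the ketone) can still epimerise under the catalytic base, so both kinetic and thermodynamic control point to the 2,3-trans relative configuration (racemic at this stage). The step needs O-arylation to outrun E1cB dehydration and aldol–Tishchenko hydride transfer, which the absence of stoichiometric base, the near-equimolar aldehyde and the ortho-acyl activation of the only C–F bond should secure.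

**Step 4**
Reactants: 8 (±)-trans-3-[4-(allyloxy)benzyl]-2-(2,4-dimethoxyphenyl)-7-methoxychroman-4-one
Product: 10 (2R,3R,4S)-3-[4-(allyloxy)benzyl]-2-(2,4-dimethoxyphenyl)-7-methoxychroman-4-ol, via ring-opened enone 9 (not isolated)
Conditions: RuCl[(S,S)-TsDPEN](p-cymene) (2 mol %), HCO2H (3 equiv), DBU (4 equiv), MeCN, 40 °C
Reagents that add atoms: none
Why: Noyori asymmetric transfer hydrogenation run as a dynamic kinetic resolution, in which DBU racemises 8 by E1cB opening to the achiral enone 9 and oxa-Michael reclosure (plus enolisation at C3) while the (S,S)-catalyst should reduce only the (2R,3S)-ketone, delivering hydride anti to the C3 benzyl group, which fixes C2 and C3 in the absolute sense and gives a 4S carbinol whose configuration is erased again in step 7.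

**Step 5**
Reactants: 11 4-vinylphenyl acetate; 12 4,4,5,5-tetramethyl-2-vinyl-1,3,2-dioxaborolane
Product: 13 (E)-4-[2-(4,4,5,5-tetramethyl-1,3,2-dioxaborolan-2-yl)vinyl]phenyl acetate
Conditions: second-generation Grubbs catalyst (2 mol %), CH2Cl2, 40 °C
Reagents that add atoms: none
Why: Olefin cross-metathesis of a styrene with vinyl pinacol boronate, which should be E-selective for steric reasons and is driven by loss of ethene.

**Step 6**
Reactants: 13 (E)-4-[2-(4,4,5,5-tetramethyl-1,3,2-dioxaborolan-2-yl)vinyl]phenyl acetate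
Product: 15 potassium (E)-trifluoro[2-(4-hydroxyphenyl)vinyl]borate, via phenol boronate 14 (not isolated)
Conditions: K2CO3 (cat.), MeOH, rt; then aq KHF2 (4.5 equiv), rt
Reagents that add atoms: potassium hydrogen difluoride, [K+].[F-].F
Why: Base-catalysed methanolysis of the aryl acetate followed by the standard conversion of a pinacol boronate into its trifluoroborate salt with KHF2, which retains the E geometry.

**Step 7**
Reactants: 10 (2R,3R,4S)-3-[4-(allyloxy)benzyl]-2-(2,4-dimethoxyphenyl)-7-methoxychroman-4-ol; 15 potassium (E)-trifluoro[2-(4-hydroxyphenyl)vinyl]borate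
Product: 17 (2R,3R,4R)-3-[4-(allyloxy)benzyl]-2-(2,4-dimethoxyphenyl)-4-[(E)-4-hydroxystyryl]-7-methoxychroman, via C4 benzylic cation 16 (not isolated)
Conditions: 15 (2 equiv), HBF4·OEt2 (20 mol %), MeCN, −30 °C to 0 °C
Reagents that add atoms: none
Why: Brønsted acid-catalysed dehydrative substitution of a benzhydryl-type alcohol by an alkenyltrifluoroborate, in which the cation 16 (stabilised by O1 and 7-OMe) should be attacked by the boron-bearing carbon anti to the C3 benzyl group to set the 3,4-trans (4R) centre, while loss of boron ends the reaction cleanly with retention of the E alkene.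

**Step 8**
Reactants: 17 (2R,3R,4R)-3-[4-(allyloxy)benzyl]-2-(2,4-dimethoxyphenyl)-4-[(E)-4-hydroxystyryl]-7-methoxychroman
Product: 18 caraganin C
Conditions: Pd(PPh3)4 (5 mol %), morpholine (5 equiv), THF, rt
Reagents that add atoms: none
Why: Tsuji–Trost-type deallylation, in which zerovalent palladium ionises the aryl allyl ether and morpholine captures the allyl unit under neutral conditions that should touch neither the styrene, nor the acid-labile C2–O1 bond, nor any stereocentre.

**Compound list**
1 | 1-(2-fluoro-4-methoxyphenyl)ethan-1-one | CC(=O)c1ccc(OC)cc1F | starting material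
2 | 4-(allyloxy)benzaldehyde | C=CCOc1ccc(C=O)cc1 | starting material
3 | (E)-3-[4-(allyloxy)phenyl]-1-(2-fluoro-4-methoxyphenyl)prop-2-en-1-one | COc1ccc(c(F)c1)C(=O)/C=C/c1ccc(OCC=C)cc1 | intermediate
4 | (Z)-{[3-[4-(allyloxy)phenyl]-1-(2-fluoro-4-methoxyphenyl)prop-1-en-1-yl]oxy}dimethyl(phenyl)silane | COc1ccc(c(F)c1)/C(O[Si](C)(C)c1ccccc1)=C/Cc1ccc(OCC=C)cc1 | intermediate
5 | 2,4-dimethoxybenzaldehyde | COc1ccc(C=O)c(OC)c1 | starting material
6 | tetramethylammonium enolate of 3-[4-(allyloxy)phenyl]-1-(2-fluoro-4-methoxyphenyl)propan-1-one (not isolated) | COc1ccc(c(F)c1)/C([O-])=C/Cc1ccc(OCC=C)cc1.C[N+](C)(C)C | intermediate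
7 | tetramethylammonium aldolate, equilibrating diastereomers (not isolated) | COc1ccc(c(F)c1)C(=O)C(Cc1ccc(OCC=C)cc1)C([O-])c1ccc(OC)cc1OC.C[N+](C)(C)C | intermediate
8 | (±)-trans-3-[4-(allyloxy)benzyl]-2-(2,4-dimethoxyphenyl)-7-methoxychroman-4-one (racemic, 2R,3S enantiomer drawn) | COc1ccc2c(c1)O[C@@H](c1ccc(OC)cc1OC)[C@H](Cc1ccc(OCC=C)cc1)C2=O | intermediate
9 | (E)-2-[4-(allyloxy)benzyl]-3-(2,4-dimethoxyphenyl)-1-(2-hydroxy-4-methoxyphenyl)prop-2-en-1-one (not isolated) | COc1ccc(c(O)c1)C(=O)/C(Cc1ccc(OCC=C)cc1)=C/c1ccc(OC)cc1OC | intermediate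
10 | (2R,3R,4S)-3-[4-(allyloxy)benzyl]-2-(2,4-dimethoxyphenyl)-7-methoxychroman-4-ol | COc1ccc2c(c1)O[C@@H](c1ccc(OC)cc1OC)[C@H](Cc1ccc(OCC=C)cc1)[C@@H]2O | intermediate
11 | 4-vinylphenyl acetate | CC(=O)Oc1ccc(C=C)cc1 | starting material
12 | 4,4,5,5-tetramethyl-2-vinyl-1,3,2-dioxaborolane | C=CB1OC(C)(C)C(C)(C)O1 | starting material
13 | (E)-4-[2-(4,4,5,5-tetramethyl-1,3,2-dioxaborolan-2-yl)vinyl]phenyl acetate | CC(=O)Oc1ccc(/C=C/B2OC(C)(C)C(C)(C)O2)cc1 | intermediate
14 | (E)-4-[2-(4,4,5,5-tetramethyl-1,3,2-dioxaborolan-2-yl)vinyl]phenol (not isolated) | Oc1ccc(/C=C/B2OC(C)(C)C(C)(C)O2)cc1 | intermediate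
15 | potassium (E)-trifluoro[2-(4-hydroxyphenyl)vinyl]borate | [K+].Oc1ccc(/C=C/[B-](F)(F)F)cc1 | intermediate
16 | (2R,3S)-3-[4-(allyloxy)benzyl]-2-(2,4-dimethoxyphenyl)-7-methoxychroman-4-ylium (not isolated) | COc1ccc2c(c1)O[C@@H](c1ccc(OC)cc1OC)[C@H](Cc1ccc(OCC=C)cc1)[CH+]2 | intermediate
17 | (2R,3R,4R)-3-[4-(allyloxy)benzyl]-2-(2,4-dimethoxyphenyl)-4-[(E)-4-hydroxystyryl]-7-methoxychroman | COc1ccc2c(c1)O[C@@H](c1ccc(OC)cc1OC)[C@H](Cc1ccc(OCC=C)cc1)[C@H]2/C=C/c1ccc(O)cc1 | intermediate
18 | caraganin C, (2R,3R,4R) | COc1ccc2c(c1)O[C@@H](c1ccc(OC)cc1OC)[C@H](Cc1ccc(O)cc1)[C@H]2/C=C/c1ccc(O)cc1 | target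

**Total step count:** 8. **Longest linear sequence:** 6 (steps 1, 2, 3, 4, 7, 8).

**Steps most likely to fail**

1. **Step 3.**
   - Risk: the alkoxide may pass its charge to C3 and lose hydroxide (E1cB dehydration). It may also transfer hydride to a second aldehyde, or be capped by silyl transfer faster than it attacks C8a, so that the fluoride chain stalls.
   - Fallback (known chemistry, ring C closed from the phenol side): it sets out from 4 and comes back at 8. Mild hydrolysis of 4 (aq HCl, THF) should give 3-[4-(allyloxy)phenyl]-1-(2-fluoro-4-methoxyphenyl)propan-1-one F1. Exchange of the activated fluoride for hydroxyl with 2-(methylsulfonyl)ethanol and NaH in DMF (SNAr, then loss of methyl vinyl sulfone) should give 3-[4-(allyloxy)phenyl]-1-(2-hydroxy-4-methoxyphenyl)propan-1-one F2. Pyrrolidine-mediated condensation of F2 with 5 in EtOH should pass through enone 9 and close by oxa-Michael addition, the classical flavanone synthesis, to 8.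

2. **Step 4.**
   - Risk: racemisation may be slower than reduction, so that enantio-convergence is lost. The ring-opened form may be reduced at its C=C bond, or the base may hold the material in the open phenoxide form.
   - Fallback (classical resolution in which the resolving group doubles as the leaving group): it sets out from 8 and comes back at 17. NaBH4 in MeOH/THF should give the racemic all-equatorial alcohol (±)-(2R*,3R*,4R*)-3-[4-(allyloxy)benzyl]-2-(2,4-dimethoxyphenyl)-7-methoxychroman-4-ol F3. Esterification with (S)-2-methoxy-2-phenylacetic acid (DCC, DMAP) should give two diastereomers that are separated by chromatography or crystallisation. These are the wanted (2R,3S,4R)-chroman-4-yl (S)-2-methoxy-2-phenylacetate F4 and the unwanted (2S,3R,4S)-chroman-4-yl (S)-2-methoxy-2-phenylacetate F5. F5 can be saponified, reoxidised and racemised for recycling. Under the conditions of step 7, F4 should ionise to the same cation 16 and give 17.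

3. **Step 7.**
   - Risk: the cation may lose the C3 proton, and reprotonation would scramble C3. It may also be attacked by the electron-rich ring B of a second molecule, or be attacked on the wrong face. In addition, the borate may protodeboronate, and prolonged acid exposure may ionise the C2–O1 bond.
   - Fallback (a stronger, non-polymerising carbon nucleophile, with the alkene built afterwards): it sets out from 10 and comes back at 18. The enol silane {[1-[4-(allyloxy)phenyl]vinyl]oxy}trimethylsilane F6 is made from commercial 1-[4-(allyloxy)phenyl]ethan-1-one with TMSOTf and Et3N. F6 should alkylate cation 16 (ZnCl2 or cat. TMSOTf, CH2Cl2, −78 °C) anti to the C3 benzyl group and give 2-{(2R,3R,4R)-3-[4-(allyloxy)benzyl]-2-(2,4-dimethoxyphenyl)-7-methoxychroman-4-yl}-1-[4-(allyloxy)phenyl]ethan-1-one F7. NaBH4 should then give the carbinol mixture 2-{(2R,3R,4R)-3-[4-(allyloxy)benzyl]-2-(2,4-dimethoxyphenyl)-7-methoxychroman-4-yl}-1-[4-(allyloxy)phenyl]ethan-1-ol F8. PPTS-catalysed dehydration in warm toluene should give the E-styrene (2R,3R,4R)-3-[4-(allyloxy)benzyl]-4-[(E)-4-(allyloxy)styryl]-2-(2,4-dimethoxyphenyl)-7-methoxychroman F9. Double deallylation under the conditions of step 8 should give 18.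

**Further compounds**
F1 | step 3 | 3-[4-(allyloxy)phenyl]-1-(2-fluoro-4-methoxyphenyl)propan-1-one | COc1ccc(c(F)c1)C(=O)CCc1ccc(OCC=C)cc1
F2 | step 3 | 3-[4-(allyloxy)phenyl]-1-(2-hydroxy-4-methoxyphenyl)propan-1-one | COc1ccc(c(O)c1)C(=O)CCc1ccc(OCC=C)cc1
F3 | step 4 | (±)-(2R*,3R*,4R*)-3-[4-(allyloxy)benzyl]-2-(2,4-dimethoxyphenyl)-7-methoxychroman-4-ol (racemic, one enantiomer drawn) | COc1ccc2c(c1)O[C@@H](c1ccc(OC)cc1OC)[C@H](Cc1ccc(OCC=C)cc1)[C@H]2O
F4 | step 4 | (2R,3S,4R)-3-[4-(allyloxy)benzyl]-2-(2,4-dimethoxyphenyl)-7-methoxychroman-4-yl (S)-2-methoxy-2-phenylacetate | COc1ccc2c(c1)O[C@@H](c1ccc(OC)cc1OC)[C@H](Cc1ccc(OCC=C)cc1)[C@H]2OC(=O)[C@@H](OC)c1ccccc1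
F5 | step 4 | (2S,3R,4S)-3-[4-(allyloxy)benzyl]-2-(2,4-dimethoxyphenyl)-7-methoxychroman-4-yl (S)-2-methoxy-2-phenylacetate | COc1ccc2c(c1)O[C@H](c1ccc(OC)cc1OC)[C@@H](Cc1ccc(OCC=C)cc1)[C@@H]2OC(=O)[C@@H](OC)c1ccccc1
F6 | step 7 | {[1-[4-(allyloxy)phenyl]vinyl]oxy}trimethylsilane | C=C(O[Si](C)(C)C)c1ccc(OCC=C)cc1
F7 | step 7 | 2-{(2R,3R,4R)-3-[4-(allyloxy)benzyl]-2-(2,4-dimethoxyphenyl)-7-methoxychroman-4-yl}-1-[4-(allyloxy)phenyl]ethan-1-one | COc1ccc2c(c1)O[C@@H](c1ccc(OC)cc1OC)[C@H](Cc1ccc(OCC=C)cc1)[C@H]2CC(=O)c1ccc(OCC=C)cc1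
F8 | step 7 | 2-{(2R,3R,4R)-3-[4-(allyloxy)benzyl]-2-(2,4-dimethoxyphenyl)-7-methoxychroman-4-yl}-1-[4-(allyloxy)phenyl]ethan-1-ol (carbinol epimers) | COc1ccc2c(c1)O[C@@H](c1ccc(OC)cc1OC)[C@H](Cc1ccc(OCC=C)cc1)[C@H]2CC(O)c1ccc(OCC=C)cc1
F9 | step 7 | (2R,3R,4R)-3-[4-(allyloxy)benzyl]-4-[(E)-4-(allyloxy)styryl]-2-(2,4-dimethoxyphenyl)-7-methoxychroman | COc1ccc2c(c1)O[C@@H](c1ccc(OC)cc1OC)[C@H](Cc1ccc(OCC=C)cc1)[C@H]2/C=C/c1ccc(OCC=C)cc1
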